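**Retrosynthetic overview**
1. Target ⇐ its bis(acetonide) by acid removal of both catechol ketals (last step).
2. Lactone ring (the only ring built, closed in the key step) ⇐ open-chain ynoate ester by forming the C3–C4 bond of the oxolane: a benzylic C–H radical closes 5-exo-dig onto the alkyne, which also sets C3 (trans to C2) and the E alkene.
3. Ynoate ester ⇐ (S)-aryl-lactate + arylpropiolic acid by esterification; the C2 configuration comes from methyl (S)-glycidate.
4. Both halves ⇐ one aryl iodide: copper-catalysed Grignard opening of the glycidate, and palladium coupling with propiolic acid.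
5. Aryl iodide ⇐ catechol by ketalisation and iodination.

Assumption: methyl (2S)-oxirane-2-carboxylate is taken as a commercial chiral building block, and the target SMILES is read as the (2S,3S)-trans lactone with an E benzylidene group.

**Step 1**
Reactants: 1 catechol (benzene-1,2-diol)
Product: 2 2,2-dimethyl-1,3-benzodioxole
Conditions: 2,2-dimethoxypropane (1.5 equiv), TsOH·H2O (2 mol%), toluene, reflux, MeOH removed over 4 Å MS (Soxhlet)
Reagents that add atoms: 2,2-dimethoxypropane, COC(C)(C)OC
Why: Acid-catalysed transketalisation closes the five-membered catechol acetonide, driven by removal of methanol.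

**Step 2**
Reactants: 2 2,2-dimethyl-1,3-benzodioxole
Product: 3 5-iodo-2,2-dimethyl-1,3-benzodioxole
Conditions: NIS (1.05 equiv), TFA (10 mol%), MeCN, 0 °C → rt, dark
Reagents that add atoms: N-iodosuccinimide, O=C1CCC(=O)N1I
Why: Electrophilic aromatic iodination goes para to a ring oxygen, and the two such positions (5 and 6) are equivalent by symmetry.

**Step 3**
Reactants: 3 5-iodo-2,2-dimethyl-1,3-benzodioxole; 4 methyl (2S)-oxirane-2-carboxylate (methyl (S)-glycidate)
Product: 6 methyl (2S)-3-(2,2-dimethyl-1,3-benzodioxol-5-yl)-2-hydroxypropanoate, via arylmagnesium chloride 5 (not isolated)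
Conditions: 3 (1.3 equiv), iPrMgCl·LiCl (1.25 equiv), THF, 0 °C → rt, 2 h; then CuI (copper monoiodide, 10 mol%), 4 (1.0 equiv), THF, −40 → −20 °C; sat. aq. NH4Cl
Reagents that add atoms: none
Why: Iodine–magnesium exchange gives the aryl Grignard, and its copper-catalysed SN2 opening of the epoxide at the unsubstituted C3 outruns ester addition at −40 °C; C2 is not touched, so the S configuration of 4 is carried into 6.

**Step 4**
Reactants: 3 5-iodo-2,2-dimethyl-1,3-benzodioxole; 7 propiolic acid (prop-2-ynoic acid)
Product: 8 3-(2,2-dimethyl-1,3-benzodioxol-5-yl)prop-2-ynoic acid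
Conditions: 7 (1.2 equiv), Pd(PPh3)4 (3 mol%), DBU (2.5 equiv), DMSO, 30 °C, 12 h; cold aq. citric acid to pH 3
Reagents that add atoms: none
Why: Copper-free Sonogashira-type coupling of the aryl iodide with the propiolate anion, run below the temperature at which arylpropiolic acids decarboxylate.

**Step 5**
Reactants: 6 methyl (2S)-3-(2,2-dimethyl-1,3-benzodioxol-5-yl)-2-hydroxypropanoate; 8 3-(2,2-dimethyl-1,3-benzodioxol-5-yl)prop-2-ynoic acid
Product: 9 methyl (2S)-3-(2,2-dimethyl-1,3-benzodioxol-5-yl)-2-{[3-(2,2-dimethyl-1,3-benzodioxol-5-yl)prop-2-ynoyl]oxy}propanoate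
Conditions: DMAP (10 mol%), CH2Cl2, 0 °C, DCC (1.1 equiv) added last, → rt, 3 h
Reagents that add atoms: none
Why: Steglich esterification acylates the secondary alcohol without breaking its C–O bond, so C2 stays S; adding DCC last at 0 °C keeps the acid from self-condensing through its anhydride.

**Step 6**
Reactants: 9 methyl (2S)-3-(2,2-dimethyl-1,3-benzodioxol-5-yl)-2-{[3-(2,2-dimethyl-1,3-benzodioxol-5-yl)prop-2-ynoyl]oxy}propanoate
Product: 12 methyl (2S,3S)-3-(2,2-dimethyl-1,3-benzodioxol-5-yl)-4-[(E)-(2,2-dimethyl-1,3-benzodioxol-5-yl)methylidene]-5-oxooxolane-2-carboxylate, via benzylic radical 10 (not isolated), via vinyl radical 11 (not isolated)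
Conditions: (n-Bu4N)4[W10O32] (3 mol%), degassed MeCN (0.02 M), 390 nm LEDs, 35 °C, Ar
Reagents that add atoms: none
Why: Proposed new method: photoexcited decatungstate abstracts the hydridic benzylic hydrogen of 9 (the C2–H is deactivated by two acceptor groups and the ketal methyls are strong primary C–H bonds), benzylic radical 10 closes 5-exo-dig onto the alkyne carbon next to the carbonyl because this gives the aryl-conjugated linear vinyl radical 11, and hydrogen return from the reduced polyoxometalate gives 12 and regenerates the catalyst, so the step is a redox-neutral cycloisomerisation in which unproductive hydrogen return to 10 only re-forms 9; the new C3 stereocentre is set trans to the C2 ester because the aryl group on the planar radical avoids the adjacent CO2Me in the ring-closing transition state (trans is also the more stable isomer), and the E alkene arises from hydrogen delivery to 11 on the open carbonyl side, away from the C3 aryl; the closest known reaction types are decatungstate-photocatalysed benzylic C–H hydroalkylation of electron-poor alkenes and alkynes (Giese type) and the tin hydride 5-exo-dig cyclisation of 2-haloalkyl alkynoates to alpha-alkylidene butyrolactones.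

**Step 7**
Reactants: 12 methyl (2S,3S)-3-(2,2-dimethyl-1,3-benzodioxol-5-yl)-4-[(E)-(2,2-dimethyl-1,3-benzodioxol-5-yl)methylidene]-5-oxooxolane-2-carboxylate
Product: 13 methyl (2S,3S)-3-(3,4-dihydroxyphenyl)-4-[(E)-(3,4-dihydroxyphenyl)methylidene]-5-oxooxolane-2-carboxylate (CNP0143432.2)
Conditions: TFA/H2O (9:1), 0 °C → rt, 1–2 h, Ar; evaporate, reversed-phase chromatography
Reagents that add atoms: none
Why: Acid-catalysed ketal hydrolysis frees both catechols under the conditions used for acetonide-protected catechols in peptide work; with no base present the methyl ester, lactone, E alkene and both stereocentres are untouched.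

**Compound list**
1 | catechol (benzene-1,2-diol) | Oc1ccccc1O | starting material
2 | 2,2-dimethyl-1,3-benzodioxole | CC1(C)Oc2ccccc2O1 | intermediate
3 | 5-iodo-2,2-dimethyl-1,3-benzodioxole | CC1(C)Oc2ccc(I)cc2O1 | intermediate
4 | methyl (2S)-oxirane-2-carboxylate | COC(=O)[C@@H]1CO1 | starting material
5 | (2,2-dimethyl-1,3-benzodioxol-5-yl)magnesium chloride (LiCl complex), not isolated | CC1(C)Oc2ccc([Mg]Cl)cc2O1 | intermediate
6 | methyl (2S)-3-(2,2-dimethyl-1,3-benzodioxol-5-yl)-2-hydroxypropanoate | COC(=O)[C@@H](O)Cc1ccc2OC(C)(C)Oc2c1 | intermediate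
7 | propiolic acid (prop-2-ynoic acid) | C#CC(=O)O | starting material
8 | 3-(2,2-dimethyl-1,3-benzodioxol-5-yl)prop-2-ynoic acid | OC(=O)C#Cc1ccc2OC(C)(C)Oc2c1 | intermediate
9 | methyl (2S)-3-(2,2-dimethyl-1,3-benzodioxol-5-yl)-2-{[3-(2,2-dimethyl-1,3-benzodioxol-5-yl)prop-2-ynoyl]oxy}propanoate | COC(=O)[C@@H](OC(=O)C#Cc1ccc2OC(C)(C)Oc2c1)Cc1ccc2OC(C)(C)Oc2c1 | intermediate
10 | benzylic radical at C3 of 9 (C2 still S), not isolated | COC(=O)[C@@H](OC(=O)C#Cc1ccc2OC(C)(C)Oc2c1)[CH]c1ccc2OC(C)(C)Oc2c1 | intermediate
11 | cyclised (2S,3S)-lactone carrying the exocyclic aryl-substituted vinyl radical, not isolated | COC(=O)[C@H]1OC(=O)C(=[C]c2ccc3OC(C)(C)Oc3c2)[C@@H]1c1ccc2OC(C)(C)Oc2c1 | intermediate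
12 | methyl (2S,3S)-3-(2,2-dimethyl-1,3-benzodioxol-5-yl)-4-[(E)-(2,2-dimethyl-1,3-benzodioxol-5-yl)methylidene]-5-oxooxolane-2-carboxylate | COC(=O)[C@H]1OC(=O)/C(=C/c2ccc3OC(C)(C)Oc3c2)[C@@H]1c1ccc2OC(C)(C)Oc2c1 | intermediate
13 | methyl (2S,3S)-3-(3,4-dihydroxyphenyl)-4-[(E)-(3,4-dihydroxyphenyl)methylidene]-5-oxooxolane-2-carboxylate | COC(=O)[C@H]1OC(=O)/C(=C/c2ccc(O)c(O)c2)[C@@H]1c1ccc(O)c(O)c1 | target

**Step count**
Total: 7 steps. Longest linear sequence: 6 steps (1 → 2 → 3 → 6 → 9 → 12 → 13, that is steps 1, 2, 3, 5, 6, 7; the branch through 8 is equally long).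

**Steps most likely to fail, with fallbacks**

Step 6 is the main risk. Ring closure through the ester tether needs the less populated ester rotamer and may be slow. The product's C3–H is benzylic and allylic, so further hydrogen abstraction could move the alkene into the ring. The lamp may also scramble E/Z. The fallback sets out from 9 and installs a radical leaving group first. Benzylic bromination (NBS, AIBN, PhCF3, 80 °C) gives methyl (2R,3RS)-3-bromo-3-(2,2-dimethyl-1,3-benzodioxol-5-yl)-2-{[3-(2,2-dimethyl-1,3-benzodioxol-5-yl)prop-2-ynoyl]oxy}propanoate F1 as both C3 epimers, used crude. The C2 descriptor changes to R only because bromine raises the priority of C3; the spatial arrangement is that of 9. Slow addition of Bu3SnH with AIBN in benzene at 80 °C (0.005 M) then runs the same 5-exo-dig closure as a tin-mediated chain, with bromine abstraction in place of C–H abstraction, and comes back to the route at 12. Material reduced before it cyclises is 9 and is recycled.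

Step 4 may fail through decarboxylation or self-coupling of propiolic acid under palladium and base, or through sluggish coupling of the electron-rich aryl iodide. The fallback sets out from 3 and builds the acid from a C2 alkyne and CO2. Sonogashira coupling with trimethylsilylacetylene (Pd(PPh3)2Cl2, CuI (copper monoiodide), Et3N, 50 °C) gives trimethyl[(2,2-dimethyl-1,3-benzodioxol-5-yl)ethynyl]silane F2. Fluoride-triggered carboxylation (CsF, CO2 at 1 atm, DMSO, rt; citric acid work-up) then comes back to the route at 8.

Step 3 may fail if the Grignard reagent attacks the methyl ester of 4 or of the product instead of opening the epoxide. The fallback sets out from 4 and removes the ester before the C–C bond is made. Saponification (KOH, EtOH, 0 °C) gives potassium (2S)-oxirane-2-carboxylate F3. Opening with 5 (2 equiv, CuI (copper monoiodide, 10 mol%), THF, −20 → 0 °C; cold dilute HCl to pH 3) gives (2S)-3-(2,2-dimethyl-1,3-benzodioxol-5-yl)-2-hydroxypropanoic acid F4. Methylation of the carboxylate (MeI, KHCO3, DMF, rt) comes back to the route at 6.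

**Further compounds**
F1 | step 6 | methyl (2R,3RS)-3-bromo-3-(2,2-dimethyl-1,3-benzodioxol-5-yl)-2-{[3-(2,2-dimethyl-1,3-benzodioxol-5-yl)prop-2-ynoyl]oxy}propanoate | COC(=O)[C@@H](OC(=O)C#Cc1ccc2OC(C)(C)Oc2c1)C(Br)c1ccc2OC(C)(C)Oc2c1
F2 | step 4 | trimethyl[(2,2-dimethyl-1,3-benzodioxol-5-yl)ethynyl]silane | C[Si](C)(C)C#Cc1ccc2OC(C)(C)Oc2c1
F3 | step 3 | potassium (2S)-oxirane-2-carboxylate | [K+].[O-]C(=O)[C@@H]1CO1
F4 | step 3 | (2S)-3-(2,2-dimethyl-1,3-benzodioxol-5-yl)-2-hydroxypropanoic acid | OC(=O)[C@@H](O)Cc1ccc2OC(C)(C)Oc2c1
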